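## Analysis of the target

Target 35 is a germacranolide: a ten-membered carbocycle (C1–C10) fused through C6 (oxygen) and C7 to an α-methylene-γ-butyrolactone (C12 carbonyl, exocyclic C11=C13). Both ring alkenes are trisubstituted. C4=C5 carries the acetoxymethyl carbon C15 and C1=C10 carries the formyl carbon C14. In each, the two ring carbons are cis to one another; the descriptors are E only because C14 and C15 are oxidised. Three contiguous stereocentres lie on one edge of the ring: C6 (R), C7 (R) and C8 (S). H6 and H7 are trans (trans-fused lactone), and the C8 acyloxy group is anti to C6 when C11–C7–C8–C9 is drawn in zigzag. The fourth centre is the (S) α-carbon of the 2-methylbutanoate. The α-methylene lactone and the enal are Michael acceptors, the C6–O bond is allylic, and O6 and O8 are both γ to C12, so translactonisation is possible. The difficulty is to close a medium ring holding two cis trisubstituted alkenes while keeping four oxygenated carbons (C8, C13, C14, C15) apart at different oxidation levels. The strategy rests on the array C8(O)–C7–C11=C13: it is a homoallylic alcohol, the retron of an allylmetal adding through its γ-carbon C7 to a C8 aldehyde. The five carbons C12, C11, C7, C6 and C5 map onto glutamic acid 14, whose stereocentre becomes C6.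

## Retrosynthetic reasoning

**End game, 35 back to 31 and 32.** The C14 aldehyde is taken back to allylic alcohol 34 and its silyl ether 33. The C8–O ester bond is then cut to give alcohol 31 and acid 32. The enal and the branched ester are the most fragile groups, so they come last. The C8 oxygen is created by the ring closure, so acylation cannot come earlier.

**Key disconnection, 31 back to 29.** The C7–C8 bond is cut. This opens the ten-membered ring and turns the α-methylene lactone into a 3-(bromomethyl)butenolide with a tethered aldehyde, compound 29. The cut is made here because one bond formation then delivers the ring, C7, C8 and the exocyclic methylene together. The lactone oxygen is already fixed on C6, so O6 and O8 are never in competition during ring formation. The forward step must attack through the γ-carbon, on the butenolide face opposite the C5 substituent, with one aldehyde face, and faster than intermolecular coupling.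

**Adjusting the ends of 29, back to 19.** The C8 aldehyde is β,γ-unsaturated and is made last, from alcohol 28 and silyl ether 27. Bromide 27 comes from alcohol 26. The C7=C11 double bond of 26 comes from selenide 24 by selenoxide elimination. Cutting C11–C13 and C11–Se leads through 23 and 21 to the saturated lactone 19. Both bonds are enolate reactions, so they must precede the acetate. C15 is acetylated at 23, where the new C13 hydroxyl is neopentyl and the two can be told apart by size.

**C4=C5, 19 back to 17 and 13.** The alkene is cut by a Wittig disconnection into lactone aldehyde 17 and the formyl-stabilised ylide 13. A stabilised ylide gives the E enal, which puts C6 trans to C15 as required. C15 enters at the aldehyde level because an ester at C15 would need a hydride reduction that the γ-lactone does not survive. The enal 18 is reduced selectively to 19.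

**Chiral pool, 17 back to 14.** Aldehyde 17 comes from alcohol 16, acid 15 and glutamic acid 14 with retention. No asymmetric step is needed for C6.

**Chain fragment, 13 back to 1, 2 and 5.** Ylide 13 is cut at C4–C15 (formylation) and C4–P (salt 11 from bromide 10). The C1=C10 alkene of 10, 9 and 8 is cut by a Horner–Wadsworth–Emmons disconnection into phosphonate 4 and aldehyde 6. The E enoate puts C2 trans to C14. Phosphonate 4 comes from 1 and 2 (bond C9–C10), and 6 from ester 5. All ester reductions of this fragment happen before the lactone is attached. The two silyl groups are chosen so that the C8 ether can be removed in the presence of the C14 ether.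

## Alternatives that were turned down

Alternative 1: The two ring ketones of cyclodecenedione A2 (C1 and C6) are reconnected to a tetrasubstituted C1=C6 double bond. This gives the Birch-type bicyclic diene A1, and the forward key step is ozonolysis of that ring-fusion alkene.
- For it: the ten-membered ring is obtained by cleaving a bond, with no dilution and no entropic penalty. C7 and C8 are set on a six-membered ring, and the ring alkene is cis by construction. On certainty of ring formation it is stronger than the chosen route.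
- Against it: ozone must distinguish a tetrasubstituted from a trisubstituted alkene in the same diene. A2 is a cyclodecane-1,6-dione with a β-keto ester and is prone to transannular aldol closure back to a bicycle. The alkene of A2 sits at C3/C4 and must be moved to C4/C5, and C15 is still a methyl group.
- Still to do after the key step: the C6 ketone must be reduced with facial control on a floppy ring, the C1 ketone turned into the C1=C10 enal, and C13 added.
- Comparison: the chosen route risks the ring closure but forms C7–C8, both stereocentres and the methylene lactone at once, with every carbon at or near its final oxidation level.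

Alternative 2: The C7 acetic ester arm of dienone A5 is removed (alkylating agent A4), and the C8–C9 bond is exchanged for a C1–C6 bond. This contracts the ring to the cis-dialkenyl cyclohexenol A3. In the forward sense the potassium alkoxide of A3 undergoes an anionic oxy-Cope shift, and the ring-expanded enolate is trapped at C7 by A4.
- For it: the ring expansion is unimolecular and needs no dilution. Both ring alkenes and the C8, C14 and C15 oxygens are in place at once, and C8 is set by chirality transfer. In ring formation and convergence it is at least as strong as the chosen route.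
- Against it: A3 requires a β-alkoxyvinyl nucleophile to add to an enone cis to the neighbouring alkenyl group. For a cis-dialkenyl substrate the chair/boat choice decides both C8 and the C1=C10 geometry. The face of C7 alkylation on a ten-membered enolate is uncertain and C7 stays epimerisable next to the C6 ketone. The C6 ketone must then be reduced 1,2 with the correct face, and C13 introduced with base at the end.
- Comparison: the chosen route takes C6 from glutamic acid and arrives with the lactone complete, leaving only C7 and C8 to the ring-forming step.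

Alternative 3: The C1=C10 alkene of lactone A7 is opened to a C1–SO2–C10 bridge, giving the eleven-membered α-chloro sulfone A6. The forward key step is a Ramberg–Bäcklund contraction with KOt-Bu.
- For it: the large ring is closed as a sulfide by S-alkylation, which is easier than a C–C macrocyclisation. C6, C7 and C8 and the lactone are fixed beforehand, so no stereocentre depends on a macrocyclic transition state. On that point it is stronger than the chosen route.
- Against it: the alkene geometry follows from the episulfone, which is formed from a C10 epimer mixture. The strong base can also eliminate HCl toward C9. After the contraction, C13 is still missing, the C14 ester must be reduced to the aldehyde beside a lactone, and C15 must be re-protected. A6 itself needs a long linear build with three separately made stereocentres.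
- Comparison: the chosen route needs only three steps after ring closure.

Key step: step 20

Remarks on the chemistry:
- The alkene descriptors are read literally: C6 is trans to C15 on C4=C5 and C2 is trans to C14 on C1=C10, so both ring alkenes are cis within the ring.
- Germacrane numbering is used throughout: C1–C10 are the ring carbons, C11, C12 and C13 are the lactone α-carbon, carbonyl and methylene, C14 is on C10 and C15 is on C4.
- TBS = tert-butyldimethylsilyl, TBDPS = tert-butyldiphenylsilyl, TES = triethylsilyl.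
- Compounds 15 and 16 can also be bought, which would shorten the route by two steps.

## Route

Step 1
Reactants: 1 triethyl phosphonoacetate; 2 (2-bromoethoxy)(tert-butyl)dimethylsilane
Product: 4 ethyl 4-(TBS-oxy)-2-(diethoxyphosphoryl)butanoate, via sodium salt of triethyl phosphonoacetate 3 (not isolated)
Conditions: NaH, DMF, 0 °C; then 2, NaI (cat.), 60 °C
Reagents that add atoms: none
Why: C-alkylation of the phosphonoacetate carbanion by a primary bromide (SN2, iodide catalysis) is the standard way to α-substituted Horner–Wadsworth–Emmons reagents; the stereocentre formed is lost in step 3.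

Step 2
Reactants: 5 ethyl 4-bromobutanoate
Product: 6 4-bromobutanal
Conditions: i-Bu2AlH, CH2Cl2, −78 °C; aq. potassium sodium tartrate
Reagents that add atoms: none
Why: Partial ester reduction; at −78 °C the aluminium hemiacetal is stable and releases the aldehyde on work-up, and the primary bromide is inert to the hydride.

Step 3
Reactants: 4 ethyl 4-(TBS-oxy)-2-(diethoxyphosphoryl)butanoate; 6 4-bromobutanal
Product: 8 ethyl (E)-6-bromo-2-[2-(TBS-oxy)ethyl]hex-2-enoate, via sodium carbanion of the phosphonate 7 (not isolated)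
Conditions: NaH, THF, 0 °C; then 6, 0 °C to rt
Reagents that add atoms: none
Why: Horner–Wadsworth–Emmons olefination; reversible addition of the α-branched phosphonate anion should favour the E enoate, which sets C2 trans to C14 and cis to C9 as in the C1=C10 bond of the target; any Z isomer should be separable by chromatography.

Step 4
Reactants: 8 ethyl (E)-6-bromo-2-[2-(TBS-oxy)ethyl]hex-2-enoate
Product: 9 (E)-6-bromo-2-[2-(TBS-oxy)ethyl]hex-2-en-1-ol
Conditions: i-Bu2AlH (2.2 equiv), CH2Cl2, −78 °C
Reagents that add atoms: none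
Why: 1,2-Reduction of a conjugated ester to the allylic alcohol; bromide, silyl ether and alkene geometry are not affected, and no lactone is yet present.

Step 5
Reactants: 9 (E)-6-bromo-2-[2-(TBS-oxy)ethyl]hex-2-en-1-ol
Product: 10 (E)-6-bromo-1-(TBDPS-oxy)-2-[2-(TBS-oxy)ethyl]hex-2-ene
Conditions: TBDPSCl, imidazole, CH2Cl2, 0 °C to rt
Reagents that add atoms: tert-butyl(chloro)diphenylsilane, CC(C)(C)[Si](Cl)(c1ccccc1)c1ccccc1
Why: Silylation of a primary allylic alcohol; TBDPS is chosen because it outlasts the acidic fluoride cleavage of the primary TBS ether in step 18.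

Step 6
Reactants: 10 (E)-6-bromo-1-(TBDPS-oxy)-2-[2-(TBS-oxy)ethyl]hex-2-ene
Product: 11 [(E)-5-(TBDPS-oxymethyl)-7-(TBS-oxy)hept-4-en-1-yl]triphenylphosphonium bromide
Conditions: PPh3, MeCN, reflux
Reagents that add atoms: triphenylphosphine, c1ccc(P(c2ccccc2)c2ccccc2)cc1
Why: SN2 quaternisation of the phosphine by a primary bromide; the neutral conditions leave both silyl ethers intact.

Step 7
Reactants: 11 [(E)-5-(TBDPS-oxymethyl)-7-(TBS-oxy)hept-4-en-1-yl]triphenylphosphonium bromide
Product: 13 (E)-6-(TBDPS-oxymethyl)-8-(TBS-oxy)-2-(triphenylphosphoranylidene)oct-5-enal, via alkylidene phosphorane 12 (not isolated)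
Conditions: KOt-Bu (2.2 equiv), THF, 0 °C; then HCO2Et, 0 °C to rt
Reagents that add atoms: ethyl formate, CCOC=O
Why: C-formylation of a non-stabilised ylide by a formate ester (ylide acylation), followed by deprotonation of the acyl phosphonium, gives the isolable formyl-stabilised ylide; C15 thus enters at the aldehyde level and no ester reduction is needed once the lactone is attached.

Step 8
Reactants: 14 L-glutamic acid
Product: 15 (S)-5-oxotetrahydrofuran-2-carboxylic acid
Conditions: NaNO2, aq. HCl, 0 °C to rt
Reagents that add atoms: none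
Why: Diazotisation; the α-carboxylate displaces N2 to an α-lactone that the γ-carboxylate opens, and the two inversions give net retention, so the (S) centre of 14 becomes C6.

Step 9
Reactants: 15 (S)-5-oxotetrahydrofuran-2-carboxylic acid
Product: 16 (S)-5-(hydroxymethyl)dihydrofuran-2(3H)-one
Conditions: BH3·SMe2, THF, 0 °C to rt; MeOH
Reagents that add atoms: none
Why: Borane reduces a free carboxylic acid much faster than a lactone (chemoselective acid reduction).

Step 10
Reactants: 16 (S)-5-(hydroxymethyl)dihydrofuran-2(3H)-one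
Product: 17 (S)-5-oxotetrahydrofuran-2-carbaldehyde
Conditions: Dess–Martin periodinane, CH2Cl2, 0 °C to rt; non-aqueous work-up, used crude
Reagents that add atoms: none
Why: Dess–Martin oxidation under neutral conditions; the α-acyloxy aldehyde hydrates and enolises easily, so it should be taken on at once without chromatography.

Step 11
Reactants: 17 (S)-5-oxotetrahydrofuran-2-carbaldehyde; 13 (E)-6-(TBDPS-oxymethyl)-8-(TBS-oxy)-2-(triphenylphosphoranylidene)oct-5-enal
Product: 18 (S)-5-[(1E,5E)-2-formyl-6-(TBDPS-oxymethyl)-8-(TBS-oxy)octa-1,5-dien-1-yl]dihydrofuran-2(3H)-one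
Conditions: toluene, 80 °C (17 in excess)
Reagents that add atoms: none
Why: Wittig olefination with a formyl-stabilised ylide should give the E enal, with C6 trans to C15 and cis to C3 as the target needs; the ylide does not touch the lactone.

Step 12
Reactants: 18 (S)-5-[(1E,5E)-2-formyl-6-(TBDPS-oxymethyl)-8-(TBS-oxy)octa-1,5-dien-1-yl]dihydrofuran-2(3H)-one
Product: 19 (S)-5-[(1E,5E)-2-(hydroxymethyl)-6-(TBDPS-oxymethyl)-8-(TBS-oxy)octa-1,5-dien-1-yl]dihydrofuran-2(3H)-one
Conditions: NaBH4, CeCl3·7H2O, MeOH, −78 to −20 °C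
Reagents that add atoms: none
Why: Luche reduction: clean 1,2-reduction of the enal at low temperature, where a γ-lactone is not reduced.

Step 13
Reactants: 19 (S)-5-[(1E,5E)-2-(hydroxymethyl)-6-(TBDPS-oxymethyl)-8-(TBS-oxy)octa-1,5-dien-1-yl]dihydrofuran-2(3H)-one
Product: 21 (5S)-5-[(1E,5E)-2-(hydroxymethyl)-6-(TBDPS-oxymethyl)-8-(TBS-oxy)octa-1,5-dien-1-yl]-3-(phenylselanyl)dihydrofuran-2(3H)-one (both C3 epimers), via dilithium alkoxide enolate 20 (not isolated)
Conditions: LiN(i-Pr)2 (2.2 equiv), THF, −78 °C; then PhSeBr; aq. NH4Cl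
Reagents that add atoms: phenylselanyl bromide, Br[Se]c1ccccc1
Why: Kinetic lactone enolate formation and α-selenenylation at C11; the C15 alkoxide is a spectator and any O–Se bond formed there is lost on work-up; the C11 epimers are both carried on because C11 becomes sp2 in step 16.

Step 14
Reactants: 21 (5S)-5-[(1E,5E)-2-(hydroxymethyl)-6-(TBDPS-oxymethyl)-8-(TBS-oxy)octa-1,5-dien-1-yl]-3-(phenylselanyl)dihydrofuran-2(3H)-one
Product: 23 (5S)-3-(hydroxymethyl)-5-[(1E,5E)-2-(hydroxymethyl)-6-(TBDPS-oxymethyl)-8-(TBS-oxy)octa-1,5-dien-1-yl]-3-(phenylselanyl)dihydrofuran-2(3H)-one (both C3 epimers), via dilithium seleno enolate 22 (not isolated)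
Conditions: LiN(i-Pr)2 (2.2 equiv), THF, −78 °C; then CH2O (gas); aq. NH4Cl
Reagents that add atoms: formaldehyde, C=O
Why: Aldol addition of the selenium-stabilised lactone enolate to monomeric formaldehyde installs C13 on the now quaternary C11.

Step 15
Reactants: 23 (5S)-3-(hydroxymethyl)-5-[(1E,5E)-2-(hydroxymethyl)-6-(TBDPS-oxymethyl)-8-(TBS-oxy)octa-1,5-dien-1-yl]-3-(phenylselanyl)dihydrofuran-2(3H)-one
Product: 24 (5S)-5-[(1E,5E)-2-(acetoxymethyl)-6-(TBDPS-oxymethyl)-8-(TBS-oxy)octa-1,5-dien-1-yl]-3-(hydroxymethyl)-3-(phenylselanyl)dihydrofuran-2(3H)-one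
Conditions: AcCl (1.05 equiv), 2,4,6-collidine, CH2Cl2, −78 °C
Reagents that add atoms: acetyl chloride, CC(Cl)=O
Why: Kinetically controlled acylation should take the unhindered allylic C15 hydroxyl and leave the neopentyl C13 hydroxyl on the quaternary carbon; the acetate is introduced only now because it would not survive the enolate steps.

Step 16
Reactants: 24 (5S)-5-[(1E,5E)-2-(acetoxymethyl)-6-(TBDPS-oxymethyl)-8-(TBS-oxy)octa-1,5-dien-1-yl]-3-(hydroxymethyl)-3-(phenylselanyl)dihydrofuran-2(3H)-one
Product: 26 (R)-5-[(1E,5E)-2-(acetoxymethyl)-6-(TBDPS-oxymethyl)-8-(TBS-oxy)octa-1,5-dien-1-yl]-3-(hydroxymethyl)furan-2(5H)-one, via selenoxide 25 (not isolated)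
Conditions: 30% aq. H2O2, pyridine, CH2Cl2, 0 °C to rt
Reagents that add atoms: none
Why: Selenide oxidation and syn-elimination of the selenoxide; elimination runs toward C7–H and not toward the carbinol carbon C13 (selenoxides avoid forming enols), so the endocyclic butenolide results, and the buffered mild medium spares the trisubstituted alkenes and the acidic C6–H.

Step 17
Reactants: 26 (R)-5-[(1E,5E)-2-(acetoxymethyl)-6-(TBDPS-oxymethyl)-8-(TBS-oxy)octa-1,5-dien-1-yl]-3-(hydroxymethyl)furan-2(5H)-one
Product: 27 (R)-5-[(1E,5E)-2-(acetoxymethyl)-6-(TBDPS-oxymethyl)-8-(TBS-oxy)octa-1,5-dien-1-yl]-3-(bromomethyl)furan-2(5H)-one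
Conditions: CBr4, PPh3, CH2Cl2, 0 °C
Reagents that add atoms: carbon tetrabromide, BrC(Br)(Br)Br
Why: Appel bromination of the only free primary allylic alcohol under neutral conditions; acetate and silyl ethers are untouched.

Step 18
Reactants: 27 (R)-5-[(1E,5E)-2-(acetoxymethyl)-6-(TBDPS-oxymethyl)-8-(TBS-oxy)octa-1,5-dien-1-yl]-3-(bromomethyl)furan-2(5H)-one
Product: 28 (R)-5-[(1E,5E)-2-(acetoxymethyl)-6-(TBDPS-oxymethyl)-8-hydroxyocta-1,5-dien-1-yl]-3-(bromomethyl)furan-2(5H)-one
Conditions: HF·pyridine, pyridine, THF, 0 °C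
Reagents that add atoms: none
Why: Buffered HF·pyridine cleaves a primary alkyl TBS ether far faster than a TBDPS ether; the weakly nucleophilic medium should spare the allylic bromide and the acetate.

Step 19
Reactants: 28 (R)-5-[(1E,5E)-2-(acetoxymethyl)-6-(TBDPS-oxymethyl)-8-hydroxyocta-1,5-dien-1-yl]-3-(bromomethyl)furan-2(5H)-one
Product: 29 (R)-5-[(1E,5E)-2-(acetoxymethyl)-6-(TBDPS-oxymethyl)-8-oxoocta-1,5-dien-1-yl]-3-(bromomethyl)furan-2(5H)-one
Conditions: Dess–Martin periodinane, NaHCO3, CH2Cl2, 0 °C; used at once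
Reagents that add atoms: none
Why: Buffered Dess–Martin oxidation gives the β,γ-unsaturated C8 aldehyde without the acid or base that would move C1=C10 into conjugation.

Step 20
Reactants: 29 (R)-5-[(1E,5E)-2-(acetoxymethyl)-6-(TBDPS-oxymethyl)-8-oxoocta-1,5-dien-1-yl]-3-(bromomethyl)furan-2(5H)-one
Product: 31 (6R,7R,8S)-15-acetoxy-14-(TBDPS-oxy)-8-hydroxygermacra-1(10),4,11(13)-trien-12,6-olide with both ring alkenes cis in the ring, via allylchromium dichloride 30 (not isolated)
Conditions: CrCl2 (6 equiv), THF, rt, 29 added slowly to a final concentration of about 2 mM; aq. NH4Cl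
Reagents that add atoms: none
Why: Two equivalents of CrCl2 (divalent chromium) reduce the C13–Br bond of 29 to the trivalent allylchromium 30, which is nucleophilic toward the aldehyde only and leaves lactone, acetate and silyl ether alone. The aldehyde oxygen binds chromium and the C–C bond forms at the γ-carbon C7 through a six-membered chair transition state (Cr, C13, C11, C7, C8, O), so the double bond moves to C11=C13 and the α-methylene lactone appears. The closest known reaction type is the Nozaki–Hiyama–Kishi allylation, established for γ-selective additions of 3-(bromomethyl)furan-2(5H)-ones to aldehydes and for intramolecular closures of ten-membered carbocycles from (alkoxycarbonyl)allyl bromides. The ten-membered ring is closed by this intramolecular carbonyl addition (formally 10-exo-trig at C8), with the lactone ring already in place. C7 is controlled by C6: the tether leaves C6 through C5 on one face of the flat butenolide and the aldehyde reaches C7 from the other, which gives the trans ring fusion, also the less strained one for a ten-membered ring. C8 is controlled by the chair: the cyclic allyl unit has a fixed geometry with C6 trans to C13, and with C9 equatorial (the position that also points toward C5) the anti relation of C6 and O8, that is 8S, results. The step needs γ- over α-attack, secured by the closed transition state, and ring closure over oligomerisation, secured by slow addition at high dilution. The neutral medium should keep the β,γ-unsaturated aldehyde from isomerising, and the chromium alkoxide is too weak a nucleophile to translactonise before work-up.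

Step 21
Reactants: 31 (6R,7R,8S)-15-acetoxy-14-(TBDPS-oxy)-8-hydroxygermacra-1(10),4,11(13)-trien-12,6-olide; 32 (S)-2-methylbutanoic acid
Product: 33 (6R,7R,8S)-15-acetoxy-14-(TBDPS-oxy)-8-[(S)-2-methylbutanoyloxy]germacra-1(10),4,11(13)-trien-12,6-olide
Conditions: N,N′-dicyclohexylcarbodiimide, 4-(dimethylamino)pyridine (cat.), CH2Cl2, 0 °C to rt
Reagents that add atoms: none
Why: Steglich esterification of the secondary C8 alcohol with retention at C8; low temperature and a catalytic amount of the acyl-transfer catalyst limit epimerisation of the α-centre of the acid.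

Step 22
Reactants: 33 (6R,7R,8S)-15-acetoxy-14-(TBDPS-oxy)-8-[(S)-2-methylbutanoyloxy]germacra-1(10),4,11(13)-trien-12,6-olide
Product: 34 (6R,7R,8S)-15-acetoxy-14-hydroxy-8-[(S)-2-methylbutanoyloxy]germacra-1(10),4,11(13)-trien-12,6-olide
Conditions: HF·pyridine, pyridine, THF, 0 °C to rt
Reagents that add atoms: none
Why: Fluoride cleavage of the primary allylic TBDPS ether under buffered acidic conditions, which leave both esters and the α-methylene lactone intact (no basic fluoride, so no acyl migration or conjugate addition).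

Step 23
Reactants: 34 (6R,7R,8S)-15-acetoxy-14-hydroxy-8-[(S)-2-methylbutanoyloxy]germacra-1(10),4,11(13)-trien-12,6-olide
Product: 35 target, (6R,7R,8S)-15-acetoxy-8-[(S)-2-methylbutanoyloxy]-14-oxogermacra-1(10),4,11(13)-trien-12,6-olide
Conditions: MnO2, CH2Cl2, rt
Reagents that add atoms: none
Why: MnO2 oxidises the primary allylic alcohol selectively to the enal under neutral conditions, without touching the alkene geometry or the other groups.

## Compound list

1 | triethyl phosphonoacetate | CCOC(=O)CP(=O)(OCC)OCC | starting material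
2 | (2-bromoethoxy)(tert-butyl)dimethylsilane | BrCCO[Si](C)(C)C(C)(C)C | starting material
3 | sodium salt of triethyl phosphonoacetate (carbanion) | [Na+].CCOC(=O)[CH-]P(=O)(OCC)OCC | intermediate
4 | ethyl 4-[(tert-butyldimethylsilyl)oxy]-2-(diethoxyphosphoryl)butanoate (racemic) | CCOC(=O)C(CCO[Si](C)(C)C(C)(C)C)P(=O)(OCC)OCC | intermediate
5 | ethyl 4-bromobutanoate | CCOC(=O)CCCBr | starting material
6 | 4-bromobutanal | O=CCCCBr | intermediate
7 | sodium carbanion of phosphonate 4 | [Na+].CCOC(=O)[C-](CCO[Si](C)(C)C(C)(C)C)P(=O)(OCC)OCC | intermediate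
8 | ethyl (E)-6-bromo-2-[2-[(tert-butyldimethylsilyl)oxy]ethyl]hex-2-enoate | CCOC(=O)/C(CCO[Si](C)(C)C(C)(C)C)=C/CCCBr | intermediate
9 | (E)-6-bromo-2-[2-[(tert-butyldimethylsilyl)oxy]ethyl]hex-2-en-1-ol | OC/C(CCO[Si](C)(C)C(C)(C)C)=C/CCCBr | intermediate
10 | [[(E)-6-bromo-2-[2-[(tert-butyldimethylsilyl)oxy]ethyl]hex-2-en-1-yl]oxy](tert-butyl)diphenylsilane | CC(C)(C)[Si](OC/C(CCO[Si](C)(C)C(C)(C)C)=C/CCCBr)(c1ccccc1)c1ccccc1 | intermediate
11 | [(E)-5-[[(tert-butyldiphenylsilyl)oxy]methyl]-7-[(tert-butyldimethylsilyl)oxy]hept-4-en-1-yl]triphenylphosphonium bromide | [Br-].CC(C)(C)[Si](OC/C(CCO[Si](C)(C)C(C)(C)C)=C/CCC[P+](c1ccccc1)(c1ccccc1)c1ccccc1)(c1ccccc1)c1ccccc1 | intermediate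
12 | [(E)-5-[[(tert-butyldiphenylsilyl)oxy]methyl]-7-[(tert-butyldimethylsilyl)oxy]hept-4-en-1-ylidene]triphenylphosphorane | CC(C)(C)[Si](OC/C(CCO[Si](C)(C)C(C)(C)C)=C/CCC=P(c1ccccc1)(c1ccccc1)c1ccccc1)(c1ccccc1)c1ccccc1 | intermediate
13 | (E)-6-[[(tert-butyldiphenylsilyl)oxy]methyl]-8-[(tert-butyldimethylsilyl)oxy]-2-(triphenylphosphoranylidene)oct-5-enal | O=CC(CC/C=C(/CO[Si](c1ccccc1)(c1ccccc1)C(C)(C)C)CCO[Si](C)(C)C(C)(C)C)=P(c1ccccc1)(c1ccccc1)c1ccccc1 | intermediate
14 | L-glutamic acid | N[C@@H](CCC(=O)O)C(=O)O | starting material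
15 | (S)-5-oxotetrahydrofuran-2-carboxylic acid | OC(=O)[C@@H]1CCC(=O)O1 | intermediate
16 | (S)-5-(hydroxymethyl)dihydrofuran-2(3H)-one | OC[C@@H]1CCC(=O)O1 | intermediate
17 | (S)-5-oxotetrahydrofuran-2-carbaldehyde | O=C[C@@H]1CCC(=O)O1 | intermediate
18 | (S)-5-[(1E,5E)-8-[(tert-butyldimethylsilyl)oxy]-6-[[(tert-butyldiphenylsilyl)oxy]methyl]-2-formylocta-1,5-dien-1-yl]dihydrofuran-2(3H)-one | O=C1CC[C@@H](/C=C(/C=O)CC/C=C(/CO[Si](c2ccccc2)(c2ccccc2)C(C)(C)C)CCO[Si](C)(C)C(C)(C)C)O1 | intermediate
19 | (S)-5-[(1E,5E)-8-[(tert-butyldimethylsilyl)oxy]-6-[[(tert-butyldiphenylsilyl)oxy]methyl]-2-(hydroxymethyl)octa-1,5-dien-1-yl]dihydrofuran-2(3H)-one | O=C1CC[C@@H](/C=C(/CO)CC/C=C(/CO[Si](c2ccccc2)(c2ccccc2)C(C)(C)C)CCO[Si](C)(C)C(C)(C)C)O1 | intermediate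
20 | dilithium alkoxide enolate of 19 | [Li+].[Li+].[O-]C1=CC[C@@H](/C=C(/C[O-])CC/C=C(/CO[Si](c2ccccc2)(c2ccccc2)C(C)(C)C)CCO[Si](C)(C)C(C)(C)C)O1 | intermediate
21 | (5S)-3-(phenylselanyl) derivative of 19, both C3 epimers | O=C1C([Se]c2ccccc2)C[C@@H](/C=C(/CO)CC/C=C(/CO[Si](c3ccccc3)(c3ccccc3)C(C)(C)C)CCO[Si](C)(C)C(C)(C)C)O1 | intermediate
22 | dilithium alkoxide enolate of 21 | [Li+].[Li+].[O-]C1=C([Se]c2ccccc2)C[C@@H](/C=C(/C[O-])CC/C=C(/CO[Si](c3ccccc3)(c3ccccc3)C(C)(C)C)CCO[Si](C)(C)C(C)(C)C)O1 | intermediate
23 | (5S)-3-(hydroxymethyl)-3-(phenylselanyl) lactone diol, both C3 epimers | O=C1C(CO)([Se]c2ccccc2)C[C@@H](/C=C(/CO)CC/C=C(/CO[Si](c3ccccc3)(c3ccccc3)C(C)(C)C)CCO[Si](C)(C)C(C)(C)C)O1 | intermediate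
24 | C15 monoacetate of 23 | O=C1C(CO)([Se]c2ccccc2)C[C@@H](/C=C(/COC(C)=O)CC/C=C(/CO[Si](c3ccccc3)(c3ccccc3)C(C)(C)C)CCO[Si](C)(C)C(C)(C)C)O1 | intermediate
25 | selenoxide of 24 | O=C1C(CO)([Se](=O)c2ccccc2)C[C@@H](/C=C(/COC(C)=O)CC/C=C(/CO[Si](c3ccccc3)(c3ccccc3)C(C)(C)C)CCO[Si](C)(C)C(C)(C)C)O1 | intermediate
26 | (R)-5-[(1E,5E)-2-(acetoxymethyl)-8-[(tert-butyldimethylsilyl)oxy]-6-[[(tert-butyldiphenylsilyl)oxy]methyl]octa-1,5-dien-1-yl]-3-(hydroxymethyl)furan-2(5H)-one | OCC1=C[C@@H](/C=C(/COC(C)=O)CC/C=C(/CO[Si](c2ccccc2)(c2ccccc2)C(C)(C)C)CCO[Si](C)(C)C(C)(C)C)OC1=O | intermediate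
27 | (R)-5-[(1E,5E)-2-(acetoxymethyl)-8-[(tert-butyldimethylsilyl)oxy]-6-[[(tert-butyldiphenylsilyl)oxy]methyl]octa-1,5-dien-1-yl]-3-(bromomethyl)furan-2(5H)-one | BrCC1=C[C@@H](/C=C(/COC(C)=O)CC/C=C(/CO[Si](c2ccccc2)(c2ccccc2)C(C)(C)C)CCO[Si](C)(C)C(C)(C)C)OC1=O | intermediate
28 | (R)-5-[(1E,5E)-2-(acetoxymethyl)-6-[[(tert-butyldiphenylsilyl)oxy]methyl]-8-hydroxyocta-1,5-dien-1-yl]-3-(bromomethyl)furan-2(5H)-one | BrCC1=C[C@@H](/C=C(/COC(C)=O)CC/C=C(/CO[Si](c2ccccc2)(c2ccccc2)C(C)(C)C)CCO)OC1=O | intermediate
29 | (R)-5-[(1E,5E)-2-(acetoxymethyl)-6-[[(tert-butyldiphenylsilyl)oxy]methyl]-8-oxoocta-1,5-dien-1-yl]-3-(bromomethyl)furan-2(5H)-one (key-step precursor) | BrCC1=C[C@@H](/C=C(/COC(C)=O)CC/C=C(/CO[Si](c2ccccc2)(c2ccccc2)C(C)(C)C)CC=O)OC1=O | intermediate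
30 | allylchromium dichloride from 29 (trivalent chromium on C13) | Cl[Cr](Cl)CC1=C[C@@H](/C=C(/COC(C)=O)CC/C=C(/CO[Si](c2ccccc2)(c2ccccc2)C(C)(C)C)CC=O)OC1=O | intermediate
31 | (6R,7R,8S)-15-acetoxy-14-[(tert-butyldiphenylsilyl)oxy]-8-hydroxygermacra-1(10),4,11(13)-trien-12,6-olide, ring alkenes cis in the ring | C=C1C(=O)O[C@@H]2/C=C(/COC(C)=O)CC/C=C(/CO[Si](c3ccccc3)(c3ccccc3)C(C)(C)C)C[C@H](O)[C@@H]12 | intermediate
32 | (S)-2-methylbutanoic acid | CC[C@H](C)C(=O)O | starting material
33 | (6R,7R,8S)-15-acetoxy-14-[(tert-butyldiphenylsilyl)oxy]-8-[(S)-2-methylbutanoyloxy]germacra-1(10),4,11(13)-trien-12,6-olide | C=C1C(=O)O[C@@H]2/C=C(/COC(C)=O)CC/C=C(/CO[Si](c3ccccc3)(c3ccccc3)C(C)(C)C)C[C@H](OC(=O)[C@@H](C)CC)[C@@H]12 | intermediate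
34 | (6R,7R,8S)-15-acetoxy-14-hydroxy-8-[(S)-2-methylbutanoyloxy]germacra-1(10),4,11(13)-trien-12,6-olide | C=C1C(=O)O[C@@H]2/C=C(/COC(C)=O)CC/C=C(/CO)C[C@H](OC(=O)[C@@H](C)CC)[C@@H]12 | intermediate
35 | (6R,7R,8S)-15-acetoxy-8-[(S)-2-methylbutanoyloxy]-14-oxogermacra-1(10),4,11(13)-trien-12,6-olide | C=C1C(=O)O[C@@H]2/C=C(/COC(C)=O)CC/C=C(/C=O)C[C@H](OC(=O)[C@@H](C)CC)[C@@H]12 | target

## Step count and least certain steps

Total: 23 steps. Longest linear sequence: 19 steps (1, 3, 4, 5, 6, 7, then 11 to 23).

**Step 20 (key step).** The process most likely to fail is face selection at the aldehyde carbon. The chair preference has to be expressed inside a forming ten-membered ring, and if the ring forces C9 into the axial position, the C8 epimer forms. Intermolecular coupling is the second concern and is answered only by dilution. Fallback: the cyclisation of 29 is carried through to the 8-epimeric alcohol F1. F1 is then esterified with acid 32 under Mitsunobu conditions (PPh3, diisopropyl azodicarboxylate, THF, 0 °C). This inverts C8 and rejoins the route at 33.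

**Step 11.** The likely failure is loss of configurational purity at C6, through enolisation of the α-acyloxy aldehyde 17 during a slow, heated olefination with a weakly nucleophilic formyl ylide. Fallback, from salt 11 back to 18:
- Salt 11 is deprotonated and the ylide is acylated with ethyl chloroformate (two equivalents of KOt-Bu) to the ester-stabilised ylide F2.
- F2 olefinates 17 in CH2Cl2 at room temperature to the E enoate F3.
- i-Bu2AlH at −78 °C reduces the ester and the lactone together to the lactol allylic alcohol F4.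
- PhI(OAc)2 with catalytic 2,2,6,6-tetramethylpiperidin-1-oxyl oxidises the lactol back to the lactone and the allylic alcohol to the enal, which is 18.

**Step 15.** The likely failure is insufficient discrimination between the two primary hydroxyls, giving over-acylation or acylation at C13. The same free C15 hydroxyl can also consume selenium electrophile in step 13. Fallback, from 19 back to 27:
- The C15 hydroxyl is silylated first (Et3SiCl, imidazole) to the TES ether F5.
- Selenenylation as in step 13 gives selenide F6, and hydroxymethylation as in step 14 gives alcohol F7.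
- Selenoxide elimination gives the butenolide alcohol F8, and Appel bromination gives bromide F9.
- Pyridinium p-toluenesulfonate in MeOH at 0 °C removes only the TES group to give allylic alcohol F10.
- Acetylation of F10 (AcCl, 2,6-lutidine) gives 27.

**Step 3.** The likely failure is erosion of E/Z selectivity, since an α-branched phosphonate anion adds to an unbranched aldehyde with little steric bias. Fallback, from aldehyde 6 back to 9:
- (3-Bromopropoxy)(tert-butyl)dimethylsilane and PPh3 give the phosphonium salt F11.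
- Formylation as in step 7 gives the formyl ylide F12.
- Wittig reaction of F12 with 6 in warm toluene gives the E enal F13.
- Luche reduction of F13 gives alcohol 9.

Further compounds
F1 | step 20 | (6R,7R,8R)-15-acetoxy-14-[(tert-butyldiphenylsilyl)oxy]-8-hydroxygermacra-1(10),4,11(13)-trien-12,6-olide (8-epimer of 31) | C=C1C(=O)O[C@@H]2/C=C(/COC(C)=O)CC/C=C(/CO[Si](c3ccccc3)(c3ccccc3)C(C)(C)C)C[C@@H](O)[C@@H]12
F2 | step 11 | ethyl (E)-6-[[(tert-butyldiphenylsilyl)oxy]methyl]-8-[(tert-butyldimethylsilyl)oxy]-2-(triphenylphosphoranylidene)oct-5-enoate | CCOC(=O)C(CC/C=C(/CO[Si](c1ccccc1)(c1ccccc1)C(C)(C)C)CCO[Si](C)(C)C(C)(C)C)=P(c1ccccc1)(c1ccccc1)c1ccccc1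
F3 | step 11 | (S)-5-[(1E,5E)-8-[(tert-butyldimethylsilyl)oxy]-6-[[(tert-butyldiphenylsilyl)oxy]methyl]-2-(ethoxycarbonyl)octa-1,5-dien-1-yl]dihydrofuran-2(3H)-one | O=C1CC[C@@H](/C=C(/C(=O)OCC)CC/C=C(/CO[Si](c2ccccc2)(c2ccccc2)C(C)(C)C)CCO[Si](C)(C)C(C)(C)C)O1
F4 | step 11 | (5S)-5-[(1E,5E)-8-[(tert-butyldimethylsilyl)oxy]-6-[[(tert-butyldiphenylsilyl)oxy]methyl]-2-(hydroxymethyl)octa-1,5-dien-1-yl]tetrahydrofuran-2-ol (lactol, both anomers) | OC1CC[C@@H](/C=C(/CO)CC/C=C(/CO[Si](c2ccccc2)(c2ccccc2)C(C)(C)C)CCO[Si](C)(C)C(C)(C)C)O1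
F5 | step 15 | C15 triethylsilyl ether of 19 | O=C1CC[C@@H](/C=C(/CO[Si](CC)(CC)CC)CC/C=C(/CO[Si](c2ccccc2)(c2ccccc2)C(C)(C)C)CCO[Si](C)(C)C(C)(C)C)O1
F6 | step 15 | 3-(phenylselanyl) derivative of F5, both C3 epimers | O=C1C([Se]c2ccccc2)C[C@@H](/C=C(/CO[Si](CC)(CC)CC)CC/C=C(/CO[Si](c3ccccc3)(c3ccccc3)C(C)(C)C)CCO[Si](C)(C)C(C)(C)C)O1
F7 | step 15 | 3-(hydroxymethyl)-3-(phenylselanyl) derivative of F5, both C3 epimers | O=C1C(CO)([Se]c2ccccc2)C[C@@H](/C=C(/CO[Si](CC)(CC)CC)CC/C=C(/CO[Si](c3ccccc3)(c3ccccc3)C(C)(C)C)CCO[Si](C)(C)C(C)(C)C)O1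
F8 | step 15 | (R)-3-(hydroxymethyl)butenolide with C15 triethylsilyl ether | OCC1=C[C@@H](/C=C(/CO[Si](CC)(CC)CC)CC/C=C(/CO[Si](c2ccccc2)(c2ccccc2)C(C)(C)C)CCO[Si](C)(C)C(C)(C)C)OC1=O
F9 | step 15 | (R)-3-(bromomethyl)butenolide with C15 triethylsilyl ether | BrCC1=C[C@@H](/C=C(/CO[Si](CC)(CC)CC)CC/C=C(/CO[Si](c2ccccc2)(c2ccccc2)C(C)(C)C)CCO[Si](C)(C)C(C)(C)C)OC1=O
F10 | step 15 | (R)-3-(bromomethyl)butenolide with free C15 hydroxyl | BrCC1=C[C@@H](/C=C(/CO)CC/C=C(/CO[Si](c2ccccc2)(c2ccccc2)C(C)(C)C)CCO[Si](C)(C)C(C)(C)C)OC1=O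
F11 | step 3 | [3-[(tert-butyldimethylsilyl)oxy]propyl]triphenylphosphonium bromide | [Br-].CC(C)(C)[Si](C)(C)OCCC[P+](c1ccccc1)(c1ccccc1)c1ccccc1
F12 | step 3 | 4-[(tert-butyldimethylsilyl)oxy]-2-(triphenylphosphoranylidene)butanal | O=CC(CCO[Si](C)(C)C(C)(C)C)=P(c1ccccc1)(c1ccccc1)c1ccccc1
F13 | step 3 | (E)-6-bromo-2-[2-[(tert-butyldimethylsilyl)oxy]ethyl]hex-2-enal | O=C/C(CCO[Si](C)(C)C(C)(C)C)=C/CCCBr
A1 | alternative 1 | methyl 3-[(tert-butyldimethylsilyl)oxy]-4-[2-[(tert-butyldimethylsilyl)oxy]ethyl]-6-methyl-1,2,3,4,5,8-hexahydronaphthalene-1-carboxylate (Birch-type diene, ring-fusion alkene) | COC(=O)C1C[C@H](O[Si](C)(C)C(C)(C)C)[C@@H](CCO[Si](C)(C)C(C)(C)C)C2=C1CC=C(C)C2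
A2 | alternative 1 | cyclodec-3-ene-1,6-dione with C10 methyl ester, C8 silyl ether and C7 silyloxyethyl chain | COC(=O)C1C[C@H](O[Si](C)(C)C(C)(C)C)[C@@H](CCO[Si](C)(C)C(C)(C)C)C(=O)C/C(C)=C\CC1=O
A3 | alternative 2 | cis-1,2-dialkenyl cyclohex-2-enol of the perillyl type with (E)-2-(4-methoxybenzyloxy)vinyl group on the carbinol carbon | O[C@@]1(/C=C/OCc2ccc(OC)cc2)C=C(CO[Si](C)(C)C(C)(C)C)CC[C@@H]1C(=C)CO[Si](c1ccccc1)(c1ccccc1)C(C)(C)C
A4 | alternative 2 | tert-butyl bromoacetate | BrCC(=O)OC(C)(C)C
A5 | alternative 2 | ten-membered dienone with C6 ketone, C7 tert-butoxycarbonylmethyl group and C8 4-methoxybenzyl ether | O=C1/C=C(/CO[Si](C)(C)C(C)(C)C)CC/C=C(/CO[Si](c2ccccc2)(c2ccccc2)C(C)(C)C)C[C@H](OCc2ccc(OC)cc2)[C@H]1CC(=O)OC(C)(C)C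
A6 | alternative 3 | eleven-membered α-chloro sulfone lactone with C10 allyl ester (C10 epimers) | O=C1O[C@@H]2/C=C(/CO[Si](c3ccccc3)(c3ccccc3)C(C)(C)C)CCCS(=O)(=O)C(Cl)(C(=O)OCC=C)C[C@H](O[Si](C)(C)C(C)(C)C)[C@H]2C1
A7 | alternative 3 | ten-membered diene lactone with C14 allyl ester, C8 silyl ether and C15 silyl ether | O=C1O[C@@H]2/C=C(/CO[Si](c3ccccc3)(c3ccccc3)C(C)(C)C)CC/C=C(/C(=O)OCC=C)C[C@H](O[Si](C)(C)C(C)(C)C)[C@H]2C1
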